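**Retrosynthetic overview**

1. Target ⇐ reductive radical cascade (C3–C2′ bond closing the seven-membered bridge, then 5-exo closure of the cyclopentane) of a 3-bromo-1-benzoyl-5-geranyl-3,7-diprenylbicyclo[3.3.1]nonane-2,4,9-trione with the C7 prenyl endo.
2. That trione ⇐ an adamantanol (C3–CH(OH)–C7 bridge) by retro-aldol/alkenylcerium addition and allylic hydrogenolysis; the adamantanol ⇐ a bicyclic 1,3-dibenzoyl aldehyde by exchanging the spare C3 benzoyl for prenyl and intramolecular aldol closure.
3. Bicyclic aldehyde ⇐ symmetric 2,4-dibenzoyl-6-geranylphloroglucinol + 2-(acetoxymethyl)-3-methylbut-2-enal: alkylative dearomatization, then the key ring closure, an enantioselective desymmetrizing intramolecular Michael addition (C1–C8 bond).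
4. Fragments: the enal from diethyl isopropylidenemalonate (3 steps); the acylphloroglucinol from phloroglucinol, benzoyl chloride and geraniol (3 steps); the prenyl donor from prenol (1 step).
5. Ring order: trione ring A (from the arene) → ring B (Michael) → adamantane bridge (aldol, reopened later) → seven-membered bridge → cyclopentane.

Assumption: the cinchonidinium salt gives the enantiomer drawn (otherwise its cinchoninium pseudoenantiomer is used); centres that equilibrate or are destroyed later are left undefined in the SMILES.

Core numbering used below: bicyclo[3.3.1]nonane C1 (benzoyl bridgehead), C2/C4 (ring A carbonyls), C3, C5 (geranyl bridgehead), C6 (CH2), C7, C8 (CMe2), C9 (bridging C=O). "Endo" at C7 or C3 means pointing toward the other of these two carbons.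

**Route**

Step 1
Reactants: 1 diethyl 2-(propan-2-ylidene)propanedioate
Product: 2 2-(propan-2-ylidene)propane-1,3-diol
Conditions: i-Bu2AlH (4.5 equiv), CH2Cl2, −78 → 0 °C; aq. potassium sodium tartrate
Reagents that add atoms: none
Why: 1,2-reduction of both esters of the alkylidene malonate by the electrophilic aluminium hydride leaves the tetrasubstituted alkene untouched, and no stereocentre is formed.

Step 2
Reactants: 2 2-(propan-2-ylidene)propane-1,3-diol
Product: 3 2-(hydroxymethyl)-3-methylbut-2-en-1-yl acetate
Conditions: vinyl acetate (1.2 equiv), immobilised Candida antarctica lipase B, MTBE, rt, stopped at the mono-ester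
Reagents that add atoms: vinyl acetate, CC(=O)OC=C
Why: lipase-catalysed irreversible transesterification acylates one of the two equivalent primary allylic alcohols far faster than it acylates the resulting mono-ester.

Step 3
Reactants: 3 2-(hydroxymethyl)-3-methylbut-2-en-1-yl acetate
Product: 4 2-formyl-3-methylbut-2-en-1-yl acetate
Conditions: MnO2 (15 equiv), CH2Cl2, rt
Reagents that add atoms: none
Why: chemoselective oxidation of the allylic alcohol to the enal, with the acetate untouched and no E/Z issue because the β-carbon carries two methyls.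

Step 4
Reactants: 5 phloroglucinol, 6 benzoyl chloride
Product: 7 2,4-dibenzoylphloroglucinol
Conditions: 6 (2.2 equiv), AlCl3 (4 equiv), PhNO2, 60 °C; aq. HCl
Reagents that add atoms: none
Why: twofold Friedel–Crafts C-acylation of the very electron-rich arene stops at the diketone because the third ring carbon is then strongly deactivated.

Step 5
Reactants: 8 geraniol
Product: 9 geranyl bromide
Conditions: PBr3 (0.4 equiv), Et2O, −10 °C
Reagents that add atoms: phosphorus tribromide, BrP(Br)Br
Why: SN2 displacement of the activated primary allylic alcohol at low temperature keeps the E alkene geometry.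

Step 6
Reactants: 7 2,4-dibenzoylphloroglucinol, 9 geranyl bromide
Product: 10 2,4-dibenzoyl-6-geranylphloroglucinol
Conditions: 10% aq. KOH, 0 °C → rt, 9 added slowly
Reagents that add atoms: none
Why: C-alkylation of the phenolate in water occurs at the only ring carbon that bears no acyl group, giving a C2v-symmetric arene.

Step 7
Reactants: 11 3-methylbut-2-en-1-ol
Product: 12 methyl 3-methylbut-2-en-1-yl carbonate
Conditions: ClCO2Me, pyridine, CH2Cl2, 0 °C
Reagents that add atoms: methyl chloroformate, COC(=O)Cl
Why: simple O-acylation gives the allylic carbonate that later serves as a neutral prenyl donor and internal methoxide source.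

Step 8
Reactants: 10 2,4-dibenzoyl-6-geranylphloroglucinol, 4 2-formyl-3-methylbut-2-en-1-yl acetate
Product: 14 1,3-dibenzoyl-5-geranyl-4-hydroxy-8,8-dimethyl-2,9-dioxobicyclo[3.3.1]non-3-ene-7-carbaldehyde, via dienone 13 (not isolated)
Conditions: 4 (1.5 equiv), N-(9-anthracenylmethyl)-O-allylcinchonidinium bromide (20 mol %), CsOH·H2O (5 equiv), CH2Cl2, −50 → −20 °C
Reagents that add atoms: none
Why: alkylative dearomatization at the geranyl-bearing carbon (the only ring carbon not deactivated by an acyl group) gives achiral dienone 13, whose cinchonidinium-paired dienolate closes ring B by intramolecular Michael addition of one of the two enantiotopic benzoyl-bearing carbons to the β,β-dimethyl enal, and this desymmetrization sets C1 and C5 while C7 stays epimerizable.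

Step 9
Reactants: 14 1,3-dibenzoyl-5-geranyl-4-hydroxy-8,8-dimethyl-2,9-dioxobicyclo[3.3.1]non-3-ene-7-carbaldehyde, 12 methyl 3-methylbut-2-en-1-yl carbonate
Product: 17 adamantanol (1-benzoyl-5-geranyl-3-prenyl-8,8-dimethyl trione bearing a C3–CH(OH)–C7 bridge), via benzoyl prenyl trione 15 (not isolated), via epimeric enol aldehyde 16 (not isolated)
Conditions: 12 (1.05 equiv), Pd(PPh3)4 (5 mol %), THF, rt; SiO2 plug; then K2CO3, MeOH, rt; then AcOH to pH 6
Reagents that add atoms: none
Why: Tsuji–Trost C-prenylation of the highly acidic 2-benzoyl-1,3-dione makes C3 quaternary so that methoxide removes the spare C3 benzoyl by retro-Claisen cleavage (the bridgehead C1 benzoyl cannot leave as an enolate), giving the enol aldehyde 16 as a mixture of C7 epimers that interconvert through the aldehyde enolate until the endo epimer is trapped by intramolecular aldol addition of C3, which fixes C7.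

Step 10
Reactants: 17 adamantanol, 18 (2-methylprop-1-en-1-yl)magnesium bromide
Product: 21 allylic methyl carbonate of the ring-opened endo adduct, its ring A enol capped as a methyl carbonate, via endo enol aldehyde 19 (not isolated), via allylic alcohol 20 (not isolated)
Conditions: 18 (3 equiv), CeCl3 (3 equiv), THF, −78 → −30 °C; then ClCO2Me (4 equiv), −78 → 0 °C
Reagents that add atoms: methyl chloroformate, COC(=O)Cl
Why: deprotonation of the carbinol triggers a stereospecific retro-aldol that releases only the 7-endo aldehyde 19 as its metal enolate, the non-basic organocerium reagent adds 1,2 to it at low temperature faster than C7 can epimerize, and both oxyanions are capped in situ; the new carbinol centre is removed in the next step, so its configuration does not matter.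

Step 11
Reactants: 21 allylic methyl carbonate with enol methyl carbonate
Product: 22 1-benzoyl-5-geranyl-4-hydroxy-8,8-dimethyl-3,7-diprenylbicyclo[3.3.1]non-3-ene-2,9-dione (7-endo prenyl)
Conditions: Pd(PPh3)4 (5 mol %), Bu3SnH (1.2 equiv, slow addition), THF, rt; then K2CO3, MeOH, rt
Reagents that add atoms: none
Why: palladium-catalysed allylic hydrogenolysis reduces the 1-alkyl-3,3-dimethylallyl complex at its less substituted terminus to leave the trisubstituted prenyl alkene, the enol carbonate blocks intramolecular C-allylation by C3 until it is removed by methanolysis, and no stereocentre is touched.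

Step 12
Reactants: 22 1-benzoyl-5-geranyl-4-hydroxy-8,8-dimethyl-3,7-diprenylbicyclo[3.3.1]non-3-ene-2,9-dione
Product: 24 target CNP0155129.3, via bromide 23 (not isolated)
Conditions: NBS (1.0 equiv), CH2Cl2, 0 °C, dark; solvent switch; Bu3SnH (1.3 equiv, syringe pump), AIBN (0.2 equiv), PhH, 80 °C, 5 mM
Reagents that add atoms: none
Why: in this reductive radical cascade the electrophilic C3 radical from the α-bromo-1,3-diketone adds to the CH terminus of the endo C7 prenyl group (seven-membered bridge, CMe2 turned to the less hindered C4/C6 side, setting the ring-fusion CH), the tertiary radical closes 5-exo-trig onto the C3 prenyl group with the new substituent trans to the bridge CH2 (chair-like Beckwith transition state, setting the isopropyl-bearing CH and making C3 quaternary), and the last tertiary radical takes hydrogen from Bu3SnH to give the isopropyl group.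

**Compound list**

1 | diethyl 2-(propan-2-ylidene)propanedioate | CCOC(=O)C(=C(C)C)C(=O)OCC | starting material
2 | 2-(propan-2-ylidene)propane-1,3-diol | CC(C)=C(CO)CO | intermediate
3 | 2-(hydroxymethyl)-3-methylbut-2-en-1-yl acetate | CC(C)=C(CO)COC(C)=O | intermediate
4 | 2-formyl-3-methylbut-2-en-1-yl acetate | CC(C)=C(C=O)COC(C)=O | intermediate
5 | phloroglucinol | Oc1cc(O)cc(O)c1 | starting material
6 | benzoyl chloride | O=C(Cl)c1ccccc1 | starting material
7 | 2,4-dibenzoylphloroglucinol | O=C(c1ccccc1)c1c(O)cc(O)c(C(=O)c2ccccc2)c1O | intermediate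
8 | geraniol | CC(C)=CCC/C(C)=C/CO | starting material
9 | geranyl bromide | CC(C)=CCC/C(C)=C/CBr | intermediate
10 | 2,4-dibenzoyl-6-geranylphloroglucinol | O=C(c1ccccc1)c1c(O)c(C/C=C(\C)CCC=C(C)C)c(O)c(C(=O)c2ccccc2)c1O | intermediate
11 | 3-methylbut-2-en-1-ol (prenol) | CC(C)=CCO | starting material
12 | methyl 3-methylbut-2-en-1-yl carbonate | CC(C)=CCOC(=O)OC | intermediate
13 | achiral dienone: 2,6-dibenzoyl-4-geranyl-4-(2-formyl-3-methylbut-2-enyl)-3,5-dihydroxycyclohexa-2,5-dien-1-one | O=C(c1ccccc1)C1=C(O)C(C/C=C(\C)CCC=C(C)C)(CC(C=O)=C(C)C)C(O)=C(C(=O)c2ccccc2)C1=O | intermediate (not isolated)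
14 | bicyclic aldehyde: 1,3-dibenzoyl-5-geranyl-4-hydroxy-8,8-dimethyl-2,9-dioxobicyclo[3.3.1]non-3-ene-7-carbaldehyde; bridgeheads as in the target; C7 equilibrating | O=CC1C[C@]2(C/C=C(\C)CCC=C(C)C)C(O)=C(C(=O)c3ccccc3)C(=O)[C@@](C(=O)c3ccccc3)(C2=O)C1(C)C | intermediate
15 | benzoyl prenyl trione: 1,3-dibenzoyl-5-geranyl-3-prenyl-8,8-dimethyl-2,4,9-trioxobicyclo[3.3.1]nonane-7-carbaldehyde; prenyl on the exo face of C3 (centre destroyed in the next event); C7 equilibrating | O=CC1C[C@]2(C/C=C(\C)CCC=C(C)C)C(=O)[C@](CC=C(C)C)(C(=O)c3ccccc3)C(=O)[C@@](C(=O)c3ccccc3)(C2=O)C1(C)C | intermediate (not isolated)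
16 | epimeric enol aldehyde: 1-benzoyl-5-geranyl-4-hydroxy-3-prenyl-8,8-dimethyl-2,9-dioxobicyclo[3.3.1]non-3-ene-7-carbaldehyde as the mixture of C7 epimers formed by debenzoylation, interconverting in K2CO3/MeOH | O=CC1C[C@]2(C/C=C(\C)CCC=C(C)C)C(O)=C(CC=C(C)C)C(=O)[C@@](C(=O)c3ccccc3)(C2=O)C1(C)C | intermediate (not isolated)
17 | adamantanol: 1-benzoyl-5-geranyl-3-prenyl-8,8-dimethyl-2,4,9-trione with an endo C3–CH(OH)–C7 bridge; carbinol configuration immaterial | O=C(c1ccccc1)[C@@]12C(=O)[C@@]3(CC=C(C)C)C(O)[C@H](C[C@](C/C=C(\C)CCC=C(C)C)(C3=O)C2=O)C1(C)C | intermediate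
18 | (2-methylprop-1-en-1-yl)magnesium bromide (commercial THF solution) | CC(C)=C[Mg]Br | starting material
19 | endo enol aldehyde: single 7-endo epimer of the ring-opened enol aldehyde, released from 17 by retro-aldol and present only as its metal enolate at low temperature | O=C[C@@H]1C[C@]2(C/C=C(\C)CCC=C(C)C)C(O)=C(CC=C(C)C)C(=O)[C@@](C(=O)c3ccccc3)(C2=O)C1(C)C | intermediate (not isolated)
20 | allylic alcohol: ring-opened enol trione with 7-endo CH(OH)CH=CMe2 (present as its alkoxide; carbinol epimers) | CC(C)=CC(O)[C@@H]1C[C@]2(C/C=C(\C)CCC=C(C)C)C(O)=C(CC=C(C)C)C(=O)[C@@](C(=O)c3ccccc3)(C2=O)C1(C)C | intermediate (not isolated)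
21 | bis(methyl carbonate) of 20: allylic carbonate plus enol carbonate (4-O isomer drawn; the 2-O isomer converges) | CC(C)=CC(OC(=O)OC)[C@@H]1C[C@]2(C/C=C(\C)CCC=C(C)C)C(OC(=O)OC)=C(CC=C(C)C)C(=O)[C@@](C(=O)c3ccccc3)(C2=O)C1(C)C | intermediate
22 | 1-benzoyl-5-geranyl-4-hydroxy-8,8-dimethyl-3,7-diprenylbicyclo[3.3.1]non-3-ene-2,9-dione; 7-endo prenyl | CC(C)=CC[C@@H]1C[C@]2(C/C=C(\C)CCC=C(C)C)C(O)=C(CC=C(C)C)C(=O)[C@@](C(=O)c3ccccc3)(C2=O)C1(C)C | intermediate
23 | bromide: 3-bromo-1-benzoyl-5-geranyl-8,8-dimethyl-3,7-diprenylbicyclo[3.3.1]nonane-2,4,9-trione; C3 epimers converge | CC(C)=CC[C@@H]1C[C@]2(C/C=C(\C)CCC=C(C)C)C(=O)C(Br)(CC=C(C)C)C(=O)[C@@](C(=O)c3ccccc3)(C2=O)C1(C)C | intermediate (not isolated)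
24 | target CNP0155129.3: homoadamantane trione with fused cyclopentane | CC(C)=CCC/C(C)=C/C[C@@]12C[C@H]3C[C@H]4C(C)(C)[C@H](C(C)C)C[C@]4(C1=O)C(=O)[C@@](C(=O)c1ccccc1)(C2=O)C3(C)C | target

**Step count**

Total steps: 12. Longest linear sequence: 8 (steps 1, 2, 3, 8, 9, 10, 11, 12). The other branches are steps 4 and 6 (arene), step 5 (geranyl bromide) and step 7 (prenyl carbonate).

**Steps most likely to fail, with fallbacks**

Step 8. The cascade must alkylate at carbon, form a bond between two fully substituted carbons, and be steered by the chiral cation in a desymmetrization for which there is only analogy. If the one-pot ion-pair process does not give 14 in useful enantiomeric excess, the two events are separated. Compound 10 is C-alkylated with 4 under achiral conditions (K2CO3, acetone, 0 °C) and the achiral dienone 13 is isolated. Its neutral bis-enol is then cyclized in a separate step under chiral Brønsted-acid catalysis ((R)-3,3′-bis(2,4,6-triisopropylphenyl)-1,1′-binaphthyl-2,2′-diyl hydrogen phosphate, 10 mol %, toluene, 0 °C), which activates the enal by hydrogen bonding instead of pairing a dienolate with a chiral cation. This fallback sets out from 10 and rejoins the route at 14; it makes no new compound F0.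

Step 11. The tin hydride may deliver hydrogen to the tertiary terminus, or β-hydride elimination may give a diene. The fallback builds the prenyl group in three operations from 17. Vinylmagnesium bromide with CeCl3, then ClCO2Me, gives the vinyl bis-carbonate F1. Pd(PPh3)4 with HCO2NH4 (formate delivers hydride to the more substituted terminus and so gives the terminal alkene), followed by K2CO3 in MeOH, gives the 7-endo allyl enol F2. Cross-metathesis of F2 with 2-methylbut-2-ene and the second-generation Grubbs catalyst (CH2Cl2, 40 °C) converts only the monosubstituted alkene and gives 22. This fallback sets out from 17 and comes back at 22.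

Step 12. The C3 radical may be reduced before it cyclizes, or the first addition may take the other alkene face. The fallback replaces the tin-mediated reductive cascade by an oxidative one from the enol itself. Compound 22 is treated with Mn(OAc)3·2H2O and Cu(OAc)2·H2O in AcOH at rt; the same two ring closures occur and divalent copper terminates the last radical by oxidative elimination, giving the isopropenyl cage F3. The 1,1-disubstituted alkene of F3 is then hydrogenated selectively in the presence of the trisubstituted geranyl alkenes with H2 (1 atm) and RhCl(PPh3)3 in benzene to give 24. This fallback sets out from 22 and comes back at 24.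

**Further compounds**

F0 | step 8 | none | none
F1 | step 11 | vinyl bis(methyl carbonate): analogue of 21 with CH=CH2 in place of CH=CMe2 | C=CC(OC(=O)OC)[C@@H]1C[C@]2(C/C=C(\C)CCC=C(C)C)C(OC(=O)OC)=C(CC=C(C)C)C(=O)[C@@](C(=O)c3ccccc3)(C2=O)C1(C)C
F2 | step 11 | 7-endo allyl enol: analogue of 22 with allyl at C7 | C=CC[C@@H]1C[C@]2(C/C=C(\C)CCC=C(C)C)C(O)=C(CC=C(C)C)C(=O)[C@@](C(=O)c3ccccc3)(C2=O)C1(C)C
F3 | step 12 | isopropenyl cage: target with prop-1-en-2-yl in place of isopropyl | CC(C)=CCC/C(C)=C/C[C@@]12C[C@H]3C[C@H]4C(C)(C)[C@H](C(C)=C)C[C@]4(C1=O)C(=O)[C@@](C(=O)c1ccccc1)(C2=O)C3(C)C
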